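**Retrosynthetic overview**

- The target is reached from (3S,5S)-1,7-bis[4-(benzyloxy)-3-methoxyphenyl]-3,5-bis(tert-butyldimethylsilyloxy)heptane by desilylation, monoacetylation of the two homotopic hydroxyls through a cyclic orthoester, and hydrogenolysis of the benzyl ethers.
- That heptane is cut at the aryl–C1 and aryl–C7 bonds: double 9-BBN hydroboration of (3R,5R)-3,5-bis(tert-butyldimethylsilyloxy)hepta-1,6-diene and two-fold B-alkyl Suzuki–Miyaura coupling with 1-(benzyloxy)-4-bromo-2-methoxybenzene.
- Structural feature used: each guaiacyl ring sits on an unfunctionalised CH2–CH2 arm (C1–C2 and C6–C7), and the anti C3/C5 oxygen pair flanking the C4 methylene is the 1,3-diol of a trans-cyclopent-4-ene-1,3-diol (ring C1–C2–C3 = chain C3–C4–C5; ring C4=C5 = chain C2 and C6).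
- The diene comes from double Wittig methylenation of the dialdehyde obtained by ozonolysis of the trans-bis(silyloxy)cyclopentene, itself made by Mitsunobu inversion of commercial (1S,4R)-cis-4-acetoxy-2-cyclopenten-1-ol.
- Ring order: no ring is formed. Both arene rings are purchased, and the cyclopentene is opened once it has delivered the stereodiad.

Key step: step 7

Remark: the (3S,5S)-diol with two identical arms is C2-symmetric, so its hydroxyls are homotopic and acetylation of either oxygen gives the target. 9-BBN is taken as its commercial dimer or THF solution.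

**Step 1**
Reactants: 1 (1S,4R)-cis-4-acetoxy-2-cyclopenten-1-ol
Product: 2 (1R,4R)-4-acetoxycyclopent-2-en-1-yl 4-nitrobenzoate
Conditions: 4-nitrobenzoic acid, PPh3, DIAD, THF, 0 °C to rt
Reagents that add atoms: 4-nitrobenzoic acid, O=C(O)c1ccc(cc1)[N+](=O)[O-]
Why: Mitsunobu reaction, in which the carboxylate displaces the alkoxyphosphonium group at C1 by SN2 with inversion (S to R), turning the cis-1,4 relationship into the trans (R,R) pair while the acetate-bearing centre is untouched.

**Step 2**
Reactants: 2 (1R,4R)-4-acetoxycyclopent-2-en-1-yl 4-nitrobenzoate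
Product: 3 (1R,3R)-cyclopent-4-ene-1,3-diol
Conditions: K2CO3 (0.2 equiv), MeOH, 0 °C to rt; acidic resin, filter, concentrate
Reagents that add atoms: none
Why: Base-catalysed transesterification cleaves both esters at the acyl–oxygen bond, so neither carbinol centre is touched and the C2-symmetric trans-diol should result.

**Step 3**
Reactants: 3 (1R,3R)-cyclopent-4-ene-1,3-diol
Product: 4 (3R,5R)-3,5-bis(tert-butyldimethylsilyloxy)cyclopent-1-ene
Conditions: TBSCl (2.4 equiv), imidazole, DMF, rt
Reagents that add atoms: tert-butyldimethylsilyl chloride, CC(C)(C)[Si](C)(C)Cl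
Why: Imidazole-promoted silylation of both secondary allylic hydroxyls is routine and installs groups that should survive ozonolysis, ylide, borane and aqueous base.

**Step 4**
Reactants: 4 (3R,5R)-3,5-bis(tert-butyldimethylsilyloxy)cyclopent-1-ene
Product: 6 (2R,4R)-2,4-bis(tert-butyldimethylsilyloxy)pentanedial, via secondary ozonide 5 (not isolated)
Conditions: O3, CH2Cl2, −78 °C; then PPh3, −78 °C to rt; used at once
Reagents that add atoms: ozone, [O-][O+]=O
Why: Ozonolysis by the Criegee mechanism (1,3-dipolar cycloaddition, cycloreversion and recombination to the secondary ozonide, then PPh3 reduction) cleaves the only C=C bond to the dialdehyde without touching the two silyloxy-bearing centres.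

**Step 5**
Reactants: 6 (2R,4R)-2,4-bis(tert-butyldimethylsilyloxy)pentanedial
Product: 7 (3R,5R)-3,5-bis(tert-butyldimethylsilyloxy)hepta-1,6-diene
Conditions: Ph3PCH3Br (3.0 equiv), KN(SiMe3)2 (2.8 equiv), THF, 0 °C; then 6, −78 °C to 0 °C
Reagents that add atoms: methyltriphenylphosphonium bromide, C[P+](c1ccccc1)(c1ccccc1)c1ccccc1.[Br-]
Why: Wittig methylenation, in which the non-stabilised ylide, kept free of excess base and met cold, should attack each aldehyde faster than the α-silyloxy C–H is deprotonated, so the (R,R) pair is carried into the two allylic centres of the diene.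

**Step 6**
Reactants: 8 4-bromo-2-methoxyphenol; 9 benzyl bromide
Product: 10 1-(benzyloxy)-4-bromo-2-methoxybenzene
Conditions: K2CO3, DMF, rt to 50 °C
Reagents that add atoms: none
Why: Williamson etherification of the phenoxide masks the acidic phenol for the basic coupling step with a group that is removable at the end by hydrogenolysis.

**Step 7**
Reactants: 7 (3R,5R)-3,5-bis(tert-butyldimethylsilyloxy)hepta-1,6-diene; 11 9-borabicyclo[3.3.1]nonane (9-BBN); 10 1-(benzyloxy)-4-bromo-2-methoxybenzene
Product: 13 (3S,5S)-1,7-bis[4-(benzyloxy)-3-methoxyphenyl]-3,5-bis(tert-butyldimethylsilyloxy)heptane, via bis(B-alkyl-9-BBN) borane 12 (not isolated)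
Conditions: 11 (2.5 equiv), THF, 0 °C to rt; then 3 M aq K3PO4, 10 (2.4 equiv), PdCl2(dppf) (10 mol %), DMF, 60 °C
Reagents that add atoms: none
Why: 9-BBN adds syn and anti-Markovnikov across each vinyl group, so boron ends up on the terminal carbons that become C1 and C7 and bis(alkylborane) 12 results. Aqueous K3PO4 turns each B-alkyl-9-BBN unit into a hydroxyborate, which hands its primary alkyl group (not the secondary bicyclic B–C bonds) to the arylpalladium bromide formed by oxidative addition of 10 to zerovalent palladium, and reductive elimination from the wide-bite-angle dppf complex should form each aryl–CH2 bond faster than β-hydride elimination. This is a two-fold B-alkyl Suzuki–Miyaura coupling, a known reaction class for terminal alkenes carrying allylic silyl ethers and for aryl bromides. No ring is closed and no stereocentre is made: C3 and C5 are spectators whose descriptors change from R to S only because the vinyl groups become lower-ranked CH2 arms. The step needs terminal regioselectivity, which the bulk of 9-BBN and the branched allylic silyloxy carbon secure, and complete reaction at both ends, which the excess of 11 and 10 and the independence of the two arms should secure. The silyloxy groups sit on the carbon γ to boron and to palladium, so no β-alkoxide elimination can occur.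

**Step 8**
Reactants: 13 (3S,5S)-1,7-bis[4-(benzyloxy)-3-methoxyphenyl]-3,5-bis(tert-butyldimethylsilyloxy)heptane
Product: 14 (3S,5S)-1,7-bis[4-(benzyloxy)-3-methoxyphenyl]heptane-3,5-diol
Conditions: 48% aq HF, MeCN/THF, 0 °C to rt
Reagents that add atoms: none
Why: Fluoride-mediated Si–O cleavage driven by the strong Si–F bond frees both secondary hydroxyls while benzyl and methyl aryl ethers are inert and no stereocentre reacts.

**Step 9**
Reactants: 14 (3S,5S)-1,7-bis[4-(benzyloxy)-3-methoxyphenyl]heptane-3,5-diol
Product: 16 (3S,5S)-1,7-bis[4-(benzyloxy)-3-methoxyphenyl]-5-hydroxyheptan-3-yl acetate, via cyclic orthoester 15 (not isolated)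
Conditions: MeC(OMe)3, CSA (cat.), CH2Cl2, rt; then 80% aq AcOH, rt
Reagents that add atoms: trimethyl orthoacetate, COC(C)(OC)OC; water, O
Why: Acid-catalysed orthoester exchange forms the six-membered 2-methoxy-2-methyl-1,3-dioxane and aqueous acid opens it through the dioxanylium ion and hemiorthoester to a hydroxy acetate; since the two hydroxyls are homotopic either C–O opening gives the same monoacetate, and only one acetyl group per molecule is delivered, which excludes the diacetate.

**Step 10**
Reactants: 16 (3S,5S)-1,7-bis[4-(benzyloxy)-3-methoxyphenyl]-5-hydroxyheptan-3-yl acetate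
Product: 17 (3S,5S)-5-hydroxy-1,7-bis(4-hydroxy-3-methoxyphenyl)heptan-3-yl acetate
Conditions: H2 (1 atm), 10% Pd/C, EtOAc, rt
Reagents that add atoms: none
Why: Catalytic hydrogenolysis cleaves the two benzyl aryl ethers under neutral conditions that leave the secondary acetate, the free hydroxyl and the aryl methyl ethers alone, and any 1,3-acetyl shift would be degenerate because the parent diol is C2-symmetric.

**Compound list**

1 | (1S,4R)-cis-4-acetoxy-2-cyclopenten-1-ol | O[C@@H]1C=C[C@H](OC(C)=O)C1 | starting material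
2 | (1R,4R)-4-acetoxycyclopent-2-en-1-yl 4-nitrobenzoate | O=C(O[C@H]1C=C[C@H](OC(C)=O)C1)c1ccc(cc1)[N+](=O)[O-] | intermediate
3 | (1R,3R)-cyclopent-4-ene-1,3-diol (trans) | O[C@H]1C=C[C@H](O)C1 | intermediate
4 | (3R,5R)-3,5-bis(tert-butyldimethylsilyloxy)cyclopent-1-ene (trans) | CC(C)(C)[Si](C)(C)O[C@H]1C=C[C@H](O[Si](C)(C)C(C)(C)C)C1 | intermediate
5 | secondary ozonide of 4: 2,4-bis(tert-butyldimethylsilyloxy)-6,7,8-trioxabicyclo[3.2.1]octane, silyloxy groups trans, carbinol configurations as in 4 (not isolated) | CC(C)(C)[Si](C)(C)O[C@@H]1C[C@@H](O[Si](C)(C)C(C)(C)C)[C@@H]2OO[C@H]1O2 | intermediate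
6 | (2R,4R)-2,4-bis(tert-butyldimethylsilyloxy)pentanedial | O=C[C@H](O[Si](C)(C)C(C)(C)C)C[C@H](C=O)O[Si](C)(C)C(C)(C)C | intermediate
7 | (3R,5R)-3,5-bis(tert-butyldimethylsilyloxy)hepta-1,6-diene | C=C[C@H](O[Si](C)(C)C(C)(C)C)C[C@H](C=C)O[Si](C)(C)C(C)(C)C | intermediate
8 | 4-bromo-2-methoxyphenol | COc1cc(Br)ccc1O | starting material
9 | benzyl bromide | BrCc1ccccc1 | starting material
10 | 1-(benzyloxy)-4-bromo-2-methoxybenzene | COc1cc(Br)ccc1OCc1ccccc1 | intermediate
11 | 9-borabicyclo[3.3.1]nonane (9-BBN) | B1C2CCCC1CCC2 | starting material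
12 | (3S,5S)-1,7-bis(9-borabicyclo[3.3.1]nonan-9-yl)-3,5-bis(tert-butyldimethylsilyloxy)heptane (not isolated) | CC(C)(C)[Si](C)(C)O[C@@H](CCB1C2CCCC1CCC2)C[C@H](CCB1C2CCCC1CCC2)O[Si](C)(C)C(C)(C)C | intermediate
13 | (3S,5S)-1,7-bis[4-(benzyloxy)-3-methoxyphenyl]-3,5-bis(tert-butyldimethylsilyloxy)heptane | COc1cc(CC[C@H](O[Si](C)(C)C(C)(C)C)C[C@H](CCc2ccc(OCc3ccccc3)c(OC)c2)O[Si](C)(C)C(C)(C)C)ccc1OCc1ccccc1 | intermediate
14 | (3S,5S)-1,7-bis[4-(benzyloxy)-3-methoxyphenyl]heptane-3,5-diol | COc1cc(CC[C@H](O)C[C@H](CCc2ccc(OCc3ccccc3)c(OC)c2)O)ccc1OCc1ccccc1 | intermediate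
15 | (4S,6S)-4,6-bis{2-[4-(benzyloxy)-3-methoxyphenyl]ethyl}-2-methoxy-2-methyl-1,3-dioxane (not isolated) | COc1cc(CC[C@H]2C[C@H](CCc3ccc(OCc4ccccc4)c(OC)c3)OC(C)(OC)O2)ccc1OCc1ccccc1 | intermediate
16 | (3S,5S)-1,7-bis[4-(benzyloxy)-3-methoxyphenyl]-5-hydroxyheptan-3-yl acetate | COc1cc(CC[C@H](O)C[C@H](CCc2ccc(OCc3ccccc3)c(OC)c2)OC(C)=O)ccc1OCc1ccccc1 | intermediate
17 | (3S,5S)-5-hydroxy-1,7-bis(4-hydroxy-3-methoxyphenyl)heptan-3-yl acetate | COc1cc(CC[C@H](O)C[C@H](CCc2ccc(O)c(OC)c2)OC(C)=O)ccc1O | target

**Step count and risk**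

Total step count: 10. Longest linear sequence: 9 steps (steps 1–5 and 7–10); step 6 is the one-step side branch.

Steps most likely to fail:

1. Step 7. The second coupling may stall, one arm may be lost to protodeboronation or β-hydride elimination, and oxidative addition of the electron-rich aryl bromide may be slow. The fallback sets out from 7 and reverses the metal roles. Hydroboration with 9-BBN to 12 followed by NaOH/H2O2 oxidation should give (3S,5S)-3,5-bis(tert-butyldimethylsilyloxy)heptane-1,7-diol F1. Appel iodination (I2, PPh3, imidazole, CH2Cl2) should give (3R,5R)-3,5-bis(tert-butyldimethylsilyloxy)-1,7-diiodoheptane F2; the descriptors change only through CIP ranking. Zinc insertion (Zn dust, LiCl, THF) should give [(3R,5R)-3,5-bis(tert-butyldimethylsilyloxy)heptane-1,7-diyl]bis(iodozinc) F3, which is used in solution. Negishi coupling of F3 with 10 under Pd(OAc)2/SPhos in THF returns to the route at 13.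

2. Step 5. The basic ylide may epimerise the α-silyloxy carbons of the dialdehyde and erode the anti relationship, or β-elimination and hydrate formation may compete with olefination. The fallback sets out from 6 and leaves ylide chemistry for a non-basic gem-dimetallic methylenation of the Takai–Lombardo type (Zn, CH2Br2, TiCl4, THF/CH2Cl2, 0 °C), in which a Lewis-acidic titanium methylidene transfers CH2 without an enolisable intermediate. It returns to the route at 7 and makes no new compound (F0).

3. Step 9. The cyclic orthoester may hydrolyse back to the diol instead of opening through the hemiorthoester, or acetyl transfer between molecules may give diol/diacetate mixtures. The fallback sets out from 14 and activates the diol as a tin acetal. Bu2SnO in toluene at reflux with water removal should give (4S,6S)-4,6-bis{2-[4-(benzyloxy)-3-methoxyphenyl]ethyl}-2,2-dibutyl-1,3,2-dioxastanninane F4. One equivalent of acetyl chloride in CH2Cl2 at 0 °C then acylates a single Sn–O bond, and aqueous work-up returns to the route at 16.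

**Further compounds**

F1 | step 7 | (3S,5S)-3,5-bis(tert-butyldimethylsilyloxy)heptane-1,7-diol | OCC[C@H](O[Si](C)(C)C(C)(C)C)C[C@H](CCO)O[Si](C)(C)C(C)(C)C
F2 | step 7 | (3R,5R)-3,5-bis(tert-butyldimethylsilyloxy)-1,7-diiodoheptane | ICC[C@H](O[Si](C)(C)C(C)(C)C)C[C@H](CCI)O[Si](C)(C)C(C)(C)C
F3 | step 7 | [(3R,5R)-3,5-bis(tert-butyldimethylsilyloxy)heptane-1,7-diyl]bis(iodozinc) | I[Zn]CC[C@H](O[Si](C)(C)C(C)(C)C)C[C@H](CC[Zn]I)O[Si](C)(C)C(C)(C)C
F0 | step 5 | none | none
F4 | step 9 | (4S,6S)-4,6-bis{2-[4-(benzyloxy)-3-methoxyphenyl]ethyl}-2,2-dibutyl-1,3,2-dioxastanninane | CCCC[Sn]1(CCCC)O[C@@H](CCc2ccc(OCc3ccccc3)c(OC)c2)C[C@H](CCc2ccc(OCc3ccccc3)c(OC)c2)O1
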